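The cycloheptene ring of the daucane core is cut at C5–C6 and C7–C8 (daucane numbering). Both bonds are made in one tin hydride radical relay. A C5 radical on a preformed cyclopentane attacks a vinylsilane tethered to the C4 tertiary oxygen (5-exo, C5–C6). The resulting C7 radical then closes the seven-membered ring onto a C10 ynone (7-endo, C7–C8). The step exploits the 1,3-relation of O-4 and O-6 across the ring-fusion carbon C5: the silicon tether delivers C6 cis to O-4, which fixes the trans ring fusion, and is later oxidised to the C6 hydroxyl. The precursor is a bromocyclopentyl butynone bearing a vinylsilyl ether.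

Key step: step 9

Remark on the chemistry: daucane numbering is used for the core (C1 quaternary ring-fusion carbon with methyl C15; C2, C3 ring CH2; C4 carbinol carbon with isopropyl; C5 ring-fusion CH; C6 CH–O; C7 CH2; C8 =C(CH3); C9 =CH; C10 CH–O). Both esters are (Z)-2-methylbut-2-enoates (angelates).

Step 1
Reactants: 1 3-methylcyclopent-2-en-1-one
Product: 3 trimethyl{[(3S)-3-methyl-3-[1-(trimethylsilyl)ethenyl]cyclopent-1-en-1-yl]oxy}silane, via aluminium enolate 2 (not isolated)
Conditions: ethynyltrimethylsilane, i-Bu2AlH, hexane, 55 °C (forms the alkenylalane); then 1, Cu(OTf)2 (5 mol %), chiral sulfonate-bearing imidazolinium salt (NHC ligand precursor, 5 mol %), THF, −20 to 4 °C; then TMSOTf, −78 to 0 °C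
Reagents that add atoms: [1-(trimethylsilyl)ethenyl]bis(2-methylpropyl)alumane, C=C([Si](C)(C)C)[Al](CC(C)C)CC(C)C; trimethylsilyl trifluoromethanesulfonate, C[Si](C)(C)OS(=O)(=O)C(F)(F)F
Why: Copper-catalysed asymmetric conjugate addition of the alkenylalane to the β-methyl enone should create the C1 quaternary centre under ligand control (ligand enantiomer chosen to give the S enol ether), and the regiodefined aluminium enolate is silylated on oxygen before it can equilibrate.

Step 2
Reactants: 3 silyl enol ether
Product: 4 (2R,3R)-2-bromo-3-methyl-3-[1-(trimethylsilyl)ethenyl]cyclopentan-1-one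
Conditions: NBS, THF, −78 to 0 °C
Reagents that add atoms: N-bromosuccinimide, O=C1CCC(=O)N1Br
Why: Electrophilic bromination of the silyl enol ether places bromine regiospecifically on the carbon between the carbonyl and the quaternary centre, anti to the bulky silylvinyl group and therefore cis to the ring methyl.

Step 3
Reactants: 4 bromo ketone
Product: 5 (2R,3R)-2-bromo-3-ethenyl-3-methylcyclopentan-1-one
Conditions: CF3CO2H, CH2Cl2, 0 °C, short reaction time
Reagents that add atoms: none
Why: Ipso-protodesilylation of the vinylsilane through the β-silyl cation should unmask the plain vinyl group, while the cold, brief acid treatment is meant to avoid enolisation and loss of the C–Br configuration.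

Step 4
Reactants: 5 vinyl bromo ketone
Product: 6 (1R,2R,3R)-2-bromo-3-ethenyl-3-methyl-1-(propan-2-yl)cyclopentan-1-ol
Conditions: i-PrMgCl, CeCl3 (anhydrous), THF, −78 °C; aqueous NH4Cl
Reagents that add atoms: isopropylmagnesium chloride, CC(C)[Mg]Cl
Why: 1,2-Addition of the weakly basic organocerium reagent should occur anti to the adjacent C–Br bond (polar α-halo effect), giving the cis bromohydrin whose tertiary hydroxyl is cis to the ring methyl and cannot close to an epoxide.

Step 5
Reactants: 6 bromohydrin
Product: 8 (1R,2R,3R)-2-bromo-3-hydroxy-1-methyl-3-(propan-2-yl)cyclopentane-1-carbaldehyde, via ozonide 7 (not isolated)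
Conditions: O3, CH2Cl2, −78 °C; then Me2S, −78 to 20 °C
Reagents that add atoms: ozone, [O-][O+]=O
Why: Ozonolysis of the only alkene with reductive work-up should give the non-enolisable neopentyl aldehyde, and the trans relation of the hydroxyl and formyl groups prevents lactol formation.

Step 6
Reactants: 8 hydroxy aldehyde
Product: 9 (1R,2R,3R)-2-bromo-3-{[ethenyl(dimethyl)silyl]oxy}-1-methyl-3-(propan-2-yl)cyclopentane-1-carbaldehyde
Conditions: chloro(ethenyl)dimethylsilane, imidazole, DMF, 20 °C
Reagents that add atoms: chloro(ethenyl)dimethylsilane, C=C[Si](C)(C)Cl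
Why: Silylation with a small, trimethylsilyl-sized chlorosilane should cap the hindered tertiary alcohol and install the radical acceptor on the oxygen that is cis to the C–Br carbon.

Step 7
Reactants: 9 silyl ether aldehyde
Product: 10 1-[(1R,2R,3R)-2-bromo-3-{[ethenyl(dimethyl)silyl]oxy}-1-methyl-3-(propan-2-yl)cyclopentyl]but-2-yn-1-ol (both carbinol epimers)
Conditions: prop-1-ynylmagnesium bromide, THF, −78 to 0 °C; aqueous NH4Cl
Reagents that add atoms: prop-1-yn-1-ylmagnesium bromide, CC#C[Mg]Br
Why: Alkynyl Grignard addition to the aldehyde should tolerate the secondary bromide and the silyl ether at low temperature, and the new carbinol centre is inconsequential because it is oxidised next.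

Step 8
Reactants: 10 propargylic alcohol
Product: 11 1-[(1R,2R,3R)-2-bromo-3-{[ethenyl(dimethyl)silyl]oxy}-1-methyl-3-(propan-2-yl)cyclopentyl]but-2-yn-1-one
Conditions: MnO2 (activated, excess), CH2Cl2, 20 °C
Reagents that add atoms: none
Why: Neutral manganese dioxide oxidation of the propargylic alcohol should give the ynone without cleaving the acid- and base-labile silyl ether.

Step 9
Reactants: 11 bromo ynone
Product: 12 (1S,4R,5R,6S)-6-C,4-O-(dimethylsilanediyl)-4-hydroxydauc-8-en-10-one (oxasilolane O4–SiMe2–C6 fused to the trans-hydroazulenone)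
Conditions: Bu3SnH (1.3 equiv, syringe pump, 8 h), Et3B (0.2 equiv), air, benzene (0.005 M), 20 °C
Reagents that add atoms: none
Why: Bu3Sn• abstracts bromine from C5; the secondary radical adds 5-exo-trig to the silicon-bearing vinyl carbon (C6), and the primary radical so formed at C7 adds 7-endo-dig to the β-carbon (C8) of the ynone, the α-keto vinyl radical then taking hydrogen from Bu3SnH to give the ring-cis enone. The closest known reaction type is the temporary-silicon-tethered radical cyclisation of vinylsilyl ethers of β-halo alcohols, here extended by a relay radical conjugate addition to an alkynone. The oxasilolane closes in the 5-exo-trig mode and the cycloheptenone in the 7-endo-dig mode. C5 is controlled by the tether: the oxasilolane must be cis-fused to the cyclopentane, so C6 enters cis to O-4 and to methyl C15 and trans to the C10 acyl group, whichever bromide epimer is used, which gives the trans ring fusion; C6 is controlled by the vinyl CH2 terminus lying on the convex face away from quaternary C1, which puts silicon (later oxygen) cis to H-5. The step needs the relay ring closure to outrun hydrogen transfer and the 1,2-silyl shift of the β-silyl radical, which the polarity-matched ynone, the low stannane concentration and room-temperature initiation are meant to secure. It also needs attack at C8 and not C9, which is secured by formation of the stabilised α-keto vinyl radical and by the strain of the alternative six-membered ring trans-fused to two five-membered rings.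

Step 10
Reactants: 12 silicon-bridged enone
Product: 13 (1S,4R,5R,6S,10R)-6-C,4-O-(dimethylsilanediyl)dauc-8-ene-4,10-diol
Conditions: (S)-2-methyl-CBS-oxazaborolidine (20 mol %), BH3·SMe2, THF, −30 °C; MeOH quench
Reagents that add atoms: none
Why: Corey–Bakshi–Shibata reduction, with quaternary C1 as the large and alkenyl C9 as the small ketone substituent, should deliver hydride under catalyst control to give the 10R alcohol (hydroxyl trans to methyl C15), against the intrinsic preference for attack anti to the angular methyl.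

Step 11
Reactants: 13 silicon-bridged allylic alcohol
Product: 14 (1S,4R,5S,6S,10R)-dauc-8-ene-4,6,10-triol
Conditions: H2O2 (30 % aq.), KF, KHCO3, THF/MeOH, 40 °C
Reagents that add atoms: hydrogen peroxide, OO
Why: Tamao–Fleming oxidation of the alkoxysilane should replace the C6–Si bond by C6–OH with retention and free the C4 tertiary hydroxyl, leaving the isolated trisubstituted alkene untouched.

Step 12
Reactants: 14 triol
Product: 16 (1S,4R,5S,6S,10R)-4-hydroxydauc-8-ene-6,10-diyl bis[(2Z)-2-methylbut-2-enoate], via 6-monoangelate 15 (not isolated)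
Conditions: (2Z)-2-methylbut-2-enoic acid, 2,4,6-trichlorobenzoyl chloride, Et3N, toluene, 20 °C; then 14, toluene, 80 °C
Reagents that add atoms: (2Z)-2-methylbut-2-enoic acid, C/C=C(/C)C(=O)O
Why: Yamaguchi esterification with the preformed mixed anhydride should acylate both secondary hydroxyls (C6 first, then the neopentylic C10) and leave the tertiary C4 hydroxyl free, and the absence of a nucleophilic amine catalyst avoids isomerisation of the angelate to the tiglate.

Compound list
1 | 3-methylcyclopent-2-en-1-one | CC1=CC(=O)CC1 | starting material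
2 | bis(2-methylpropyl)aluminium enolate of (3S)-3-methyl-3-[1-(trimethylsilyl)ethenyl]cyclopentanone | C=C([Si](C)(C)C)[C@@]1(C)CCC(O[Al](CC(C)C)CC(C)C)=C1 | intermediate
3 | trimethyl{[(3S)-3-methyl-3-[1-(trimethylsilyl)ethenyl]cyclopent-1-en-1-yl]oxy}silane | C=C([Si](C)(C)C)[C@@]1(C)CCC(O[Si](C)(C)C)=C1 | intermediate
4 | (2R,3R)-2-bromo-3-methyl-3-[1-(trimethylsilyl)ethenyl]cyclopentan-1-one | C=C([Si](C)(C)C)[C@@]1(C)CCC(=O)[C@@H]1Br | intermediate
5 | (2R,3R)-2-bromo-3-ethenyl-3-methylcyclopentan-1-one | C=C[C@@]1(C)CCC(=O)[C@@H]1Br | intermediate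
6 | (1R,2R,3R)-2-bromo-3-ethenyl-3-methyl-1-(propan-2-yl)cyclopentan-1-ol | C=C[C@@]1(C)CC[C@@](O)(C(C)C)[C@@H]1Br | intermediate
7 | 3-[(1R,2R,3R)-2-bromo-3-hydroxy-1-methyl-3-(propan-2-yl)cyclopentyl]-1,2,4-trioxolane (ozonide, trioxolane carbon unassigned) | O1OC(OC1)[C@@]2(C)CC[C@@](O)(C(C)C)[C@@H]2Br | intermediate
8 | (1R,2R,3R)-2-bromo-3-hydroxy-1-methyl-3-(propan-2-yl)cyclopentane-1-carbaldehyde | O=C[C@@]1(C)CC[C@@](O)(C(C)C)[C@@H]1Br | intermediate
9 | (1R,2R,3R)-2-bromo-3-{[ethenyl(dimethyl)silyl]oxy}-1-methyl-3-(propan-2-yl)cyclopentane-1-carbaldehyde | O=C[C@@]1(C)CC[C@@](O[Si](C)(C)C=C)(C(C)C)[C@@H]1Br | intermediate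
10 | 1-[(1R,2R,3R)-2-bromo-3-{[ethenyl(dimethyl)silyl]oxy}-1-methyl-3-(propan-2-yl)cyclopentyl]but-2-yn-1-ol (carbinol epimers) | CC#CC(O)[C@@]1(C)CC[C@@](O[Si](C)(C)C=C)(C(C)C)[C@@H]1Br | intermediate
11 | 1-[(1R,2R,3R)-2-bromo-3-{[ethenyl(dimethyl)silyl]oxy}-1-methyl-3-(propan-2-yl)cyclopentyl]but-2-yn-1-one | CC#CC(=O)[C@@]1(C)CC[C@@](O[Si](C)(C)C=C)(C(C)C)[C@@H]1Br | intermediate
12 | (1S,4R,5R,6S)-6-C,4-O-(dimethylsilanediyl)-4-hydroxydauc-8-en-10-one | C[Si]3(C)[C@H]1CC(C)=CC(=O)[C@@]2(C)CC[C@@](O3)(C(C)C)[C@H]12 | intermediate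
13 | (1S,4R,5R,6S,10R)-6-C,4-O-(dimethylsilanediyl)dauc-8-ene-4,10-diol | C[Si]3(C)[C@H]1CC(C)=C[C@@H](O)[C@@]2(C)CC[C@@](O3)(C(C)C)[C@H]12 | intermediate
14 | (1S,4R,5S,6S,10R)-dauc-8-ene-4,6,10-triol | O[C@H]1CC(C)=C[C@@H](O)[C@@]2(C)CC[C@@](O)(C(C)C)[C@H]12 | intermediate
15 | (1S,4R,5S,6S,10R)-4,10-dihydroxydauc-8-en-6-yl (2Z)-2-methylbut-2-enoate | C/C=C(/C)C(=O)O[C@H]1CC(C)=C[C@@H](O)[C@@]2(C)CC[C@@](O)(C(C)C)[C@H]12 | intermediate
16 | (1S,4R,5S,6S,10R)-4-hydroxydauc-8-ene-6,10-diyl bis[(2Z)-2-methylbut-2-enoate] (CNP0183261.1) | C/C=C(/C)C(=O)O[C@H]1CC(C)=C[C@@H](OC(=O)/C(C)=C\C)[C@@]2(C)CC[C@@](O)(C(C)C)[C@H]12 | target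

Total step count: 12. Longest linear sequence: 12 steps (from 1).

Steps most likely to fail

Step 9. The primary relay radical may be reduced by the stannane or undergo the 1,2-silyl shift (ring enlargement) before it closes the seven-membered ring, or the vinyl group may be attacked on its other face, which would erode the C6 configuration. The fallback sets out from 9 and comes back at 12, and forms C7–C8 by intermolecular radical trapping and the ring by aldol condensation. Methylmagnesium bromide (THF, −78 °C) should convert 9 into the secondary alcohol 1-[(1R,2R,3R)-2-bromo-3-{[ethenyl(dimethyl)silyl]oxy}-1-methyl-3-(propan-2-yl)cyclopentyl]ethan-1-ol F1. Bu3SnH/AIBN under CO (80 atm, benzene, 80 °C) should then effect the same 5-exo cyclisation and trap the relay radical with carbon monoxide, giving the oxasilolane acetaldehyde F2. A second methylmagnesium bromide addition should give the diol F3, and Dess–Martin periodinane should oxidise both carbinols to the diketone F4. Intramolecular aldol condensation (pyrrolidine, AcOH, toluene, 60 °C) between the C10 acetyl methyl and the unhindered C8 ketone should then close the enone 12; the five-membered alternative would be trans-fused to the cyclopentane and the hindered C10 ketone is the poorer electrophile.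

Step 10. Hydride delivery anti to the angular methyl C15, the intrinsic preference of the ketone, may override catalyst control and give the C10 epimer. The fallback sets out from 12 and comes back at 14, and uses substrate control followed by inversion. Luche reduction (NaBH4, CeCl3·7H2O, MeOH, 0 °C) should give the 10S alcohol F5. Mitsunobu reaction (PPh3, DEAD, 4-nitrobenzoic acid, toluene) should invert it to the 10R 4-nitrobenzoate F6. Tamao–Fleming oxidation as in step 11 should give the diol ester F7, and methanolysis (K2CO3, MeOH) should give 14.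

Step 4. Halogen–magnesium exchange, enolisation or β-hydride reduction by the isopropyl reagent may compete with 1,2-addition to the α-bromo ketone. The fallback sets out from 5 and comes back at 6, and uses an sp2 nucleophile without β-hydrogens followed by chemoselective hydrogenation. Isopropenylmagnesium bromide with CeCl3 (THF, −78 °C) should give the isopropenyl carbinol F8. Hydrogen-atom-transfer hydrogenation (Mn(dpm)3 (tris(dipivaloylmethanato)manganese), PhSiH3, t-BuOOH, i-PrOH, 20 °C) should then reduce the 1,1-disubstituted alkene in preference to the monosubstituted vinyl group and give 6.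

Further compounds
F1 | step 9 | 1-[(1R,2R,3R)-2-bromo-3-{[ethenyl(dimethyl)silyl]oxy}-1-methyl-3-(propan-2-yl)cyclopentyl]ethan-1-ol (carbinol epimers) | CC(O)[C@@]1(C)CC[C@@](O[Si](C)(C)C=C)(C(C)C)[C@@H]1Br
F2 | step 9 | cis-fused oxasilolane–cyclopentane bearing CH2CHO on C6 and 1-hydroxyethyl on C1 (7,8-bond not yet closed) | O=CC[C@@H]1[Si](C)(C)O[C@@]2(C(C)C)CC[C@](C)(C(C)O)[C@@H]12
F3 | step 9 | corresponding diol with 2-hydroxypropyl on C6 and 1-hydroxyethyl on C1 | CC(O)C[C@@H]1[Si](C)(C)O[C@@]2(C(C)C)CC[C@](C)(C(C)O)[C@@H]12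
F4 | step 9 | corresponding diketone with 2-oxopropyl on C6 and acetyl on C1 | CC(=O)C[C@@H]1[Si](C)(C)O[C@@]2(C(C)C)CC[C@](C)(C(C)=O)[C@@H]12
F5 | step 10 | (1S,4R,5R,6S,10S)-6-C,4-O-(dimethylsilanediyl)dauc-8-ene-4,10-diol | C[Si]3(C)[C@H]1CC(C)=C[C@H](O)[C@@]2(C)CC[C@@](O3)(C(C)C)[C@H]12
F6 | step 10 | (1S,4R,5R,6S,10R)-6-C,4-O-(dimethylsilanediyl)-4-hydroxydauc-8-en-10-yl 4-nitrobenzoate | C[Si]3(C)[C@H]1CC(C)=C[C@@H](OC(=O)c4ccc(cc4)[N+](=O)[O-])[C@@]2(C)CC[C@@](O3)(C(C)C)[C@H]12
F7 | step 10 | (1S,4R,5S,6S,10R)-4,6-dihydroxydauc-8-en-10-yl 4-nitrobenzoate | O[C@H]1CC(C)=C[C@@H](OC(=O)c3ccc(cc3)[N+](=O)[O-])[C@@]2(C)CC[C@@](O)(C(C)C)[C@H]12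
F8 | step 4 | (1R,2R,3R)-2-bromo-3-ethenyl-3-methyl-1-(prop-1-en-2-yl)cyclopentan-1-ol | C=C[C@@]1(C)CC[C@@](O)(C(C)=C)[C@@H]1Br
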